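**Strategy**

Numbering the core as cyclohex-5-ene-1,2,4-tricarboxylic acid, the cis carboxyls on the two allylic carbons C1 and C4 are read as the scar of a cleaved 1,2-dicarbonyl bridge, and the C2 carboxyl and the C6 propenoate, both neighbours of C1, as two former formyl groups. The precursor is therefore a mirror-symmetric bicyclo[2.2.2]octadienone dialdehyde. Oxidative dearomatisation of isovanillin to a masked ortho-benzoquinone and Diels–Alder capture by propynal forms the C5–C4 and C6–C1 bonds in one operation. An enantioselective rhodium-catalysed arylation then desymmetrises the achiral adduct and sets every ring stereocentre; Horner–Wadsworth–Emmons union with the (R)-danshensu phosphonate, ketal hydrolysis and oxidative cleavage release the ring.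

Key step: step 5

Assumptions: propynal (as a freshly distilled solution) and (R)-danshensu (free acid) are taken as purchasable. The sense of induction of the chiral diene in step 6 cannot be predicted with certainty for this substrate; the (1R,4R) ligand is written and its enantiomer would be used if a trial shows the opposite sense.

**Route**

Step 1
Reactants: 1 4-bromobenzene-1,2-diol
Product: 2 4-bromo-1,2-bis(prop-2-enyloxy)benzene
Conditions: allyl bromide (2.4 equiv), K2CO3, acetone, reflux, argon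
Reagents that add atoms: allyl bromide C=CCBr
Why: Williamson ether synthesis of both phenols; allyl is chosen because it survives every later step and leaves under neutral conditions at the end.

Step 2
Reactants: 2 4-bromo-1,2-bis(prop-2-enyloxy)benzene
Product: 5 [3,4-bis(prop-2-enyloxy)phenyl]boronic acid, via aryllithium 3 (not isolated), via lithium aryltriisopropoxyborate 4 (not isolated)
Conditions: n-BuLi, THF, −78 °C; B(OiPr)3, −78 → 25 °C; aq. HCl
Reagents that add atoms: triisopropyl borate CC(C)OB(OC(C)C)OC(C)C; water O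
Why: bromine–lithium exchange is fast at −78 °C and the aryllithium is trapped by the borate, hydrolysis then giving the boronic acid (standard lithiation–borylation).

Step 3
Reactants: 6 (R)-danshensu
Product: 7 prop-2-enyl (2R)-3-[3,4-bis(prop-2-enyloxy)phenyl]-2-hydroxypropanoate
Conditions: allyl bromide (3.3 equiv), K2CO3, DMF, 25 °C, argon
Reagents that add atoms: allyl bromide C=CCBr
Why: carbonate deprotonates only the carboxylic acid and the two phenols, so O-alkylation should leave the secondary alcohol free and the stereocentre untouched.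

Step 4
Reactants: 7 prop-2-enyl (2R)-3-[3,4-bis(prop-2-enyloxy)phenyl]-2-hydroxypropanoate; 8 2-(diethoxyphosphoryl)acetic acid
Product: 9 prop-2-enyl (2R)-3-[3,4-bis(prop-2-enyloxy)phenyl]-2-{[2-(diethoxyphosphoryl)acetyl]oxy}propanoate
Conditions: DCC, DMAP (cat.), CH2Cl2, 0 → 25 °C
Reagents that add atoms: none
Why: Steglich esterification acylates the secondary alcohol under neutral conditions with retention at the carbinol carbon.

Step 5
Reactants: 10 isovanillin (3-hydroxy-4-methoxybenzaldehyde); 11 propynal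
Product: 13 8,8-dimethoxy-7-oxobicyclo[2.2.2]octa-2,5-diene-2,6-dicarbaldehyde (achiral), via masked ortho-benzoquinone 12 (not isolated)
Conditions: 10 added slowly to PhI(OAc)2 and 11 (5 equiv) in MeOH, 0 → 25 °C
Reagents that add atoms: methanol CO
Why: PhI(OAc)2 oxidises the phenol of 10 in methanol to the 6,6-dimethoxycyclohexa-2,4-dienone 12 (a masked ortho-benzoquinone), whose ring diene then adds propynal in a concerted intermolecular [4+2] cycloaddition, the established Diels–Alder chemistry of masked ortho-benzoquinones run here with an acetylenic dienophile. The two new sigma bonds join the alkyne CH to C5 of 12 (next to the ketal carbon) and the formyl-bearing alkyne carbon to C2 of 12 (next to the ketone), closing the new cyclohexa-1,4-diene ring in one suprafacial step while the old ring becomes the ketone/ketal bridge. No stereocentre has to be controlled, because the alkyne has no faces and, with this regiochemistry, both formyl-bearing sp2 carbons flank the same bridgehead, so 13 has a mirror plane through C1, C4, C7 and C8. The selectivity needed is regiochemical (dienophile substituent next to the bridgehead alpha to the ketone, the "ortho" sense shown by acrylates and enones with such dienones); it should follow from the polarisation of the dienone, whose delta terminus C5 takes the unsubstituted dienophile carbon, and from the bulk of the gem-dimethoxy carbon, which keeps the substituted alkyne carbon on the ketone side. Dimerisation of 12 is held back by generating it slowly at 0 °C in excess propynal, and the adduct is kept below 40 °C to avoid loss of the ketal bridge as a ketene acetal.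

Step 6
Reactants: 13 8,8-dimethoxy-7-oxobicyclo[2.2.2]octa-2,5-diene-2,6-dicarbaldehyde; 5 [3,4-bis(prop-2-enyloxy)phenyl]boronic acid
Product: 14 (1R,4R,5R,6R)-5-[3,4-bis(prop-2-enyloxy)phenyl]-8,8-dimethoxy-7-oxobicyclo[2.2.2]oct-2-ene-2,6-dicarbaldehyde (aryl on C5 syn to the C2=C3 bridge, formyl on C6 trans to it)
Conditions: [RhCl(C2H4)2]2 (2.5 mol%), (1R,4R)-2,5-diphenylbicyclo[2.2.2]octa-2,5-diene (5.5 mol%), KOH (0.5 equiv), MeOH/H2O 10:1, 25–40 °C
Reagents that add atoms: none
Why: Hayashi–Miyaura conjugate arylation used as a desymmetrisation: the aryl–rhodium species (monovalent rhodium) should carbometalate one of the two enantiotopic enal bridges from the cleft between them (the other face is blocked by the gem-dimethoxy carbon C8), placing the aryl on C5 syn to the surviving enal, while the chiral diene chooses which enal reacts and so fixes C1, C4 and C5, and the enolisable C6 settles trans to the aryl in the basic medium.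

Step 7
Reactants: 14 (1R,4R,5R,6R)-5-[3,4-bis(prop-2-enyloxy)phenyl]-8,8-dimethoxy-7-oxobicyclo[2.2.2]oct-2-ene-2,6-dicarbaldehyde
Product: 15 (1R,4R,5R,6R)-5-[3,4-bis(prop-2-enyloxy)phenyl]-6-(dimethoxymethyl)-8,8-dimethoxy-7-oxobicyclo[2.2.2]oct-2-ene-2-carbaldehyde
Conditions: HC(OMe)3, CeCl3·7H2O (cat.), MeOH, 0 → 25 °C
Reagents that add atoms: trimethyl orthoformate COC(OC)OC; methanol CO
Why: lanthanide-catalysed acetalisation is faster for the saturated C6 aldehyde than for the conjugated C2 enal or the hindered ketone, so only the formyl group that must later become a carboxyl is masked and no stereocentre changes.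

Step 8
Reactants: 15 (1R,4R,5R,6R)-5-[3,4-bis(prop-2-enyloxy)phenyl]-6-(dimethoxymethyl)-8,8-dimethoxy-7-oxobicyclo[2.2.2]oct-2-ene-2-carbaldehyde; 9 prop-2-enyl (2R)-3-[3,4-bis(prop-2-enyloxy)phenyl]-2-{[2-(diethoxyphosphoryl)acetyl]oxy}propanoate
Product: 16 prop-2-enyl (2R)-3-[3,4-bis(prop-2-enyloxy)phenyl]-2-{[(2E)-3-{(1R,4R,5R,6R)-5-[3,4-bis(prop-2-enyloxy)phenyl]-6-(dimethoxymethyl)-8,8-dimethoxy-7-oxobicyclo[2.2.2]oct-2-en-2-yl}prop-2-enoyl]oxy}propanoate
Conditions: LiCl, iPr2NEt, MeCN, 25 °C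
Reagents that add atoms: none
Why: Horner–Wadsworth–Emmons olefination under Masamune–Roush conditions should convert the only free aldehyde into the E-dienoate, the mild amine base sparing the alpha-acyloxy ester stereocentre, while the bridgehead hydrogens cannot enolise.

Step 9
Reactants: 16 the dienoate ketal acetal of step 8
Product: 18 prop-2-enyl (2R)-3-[3,4-bis(prop-2-enyloxy)phenyl]-2-{[(2E)-3-{(1R,4R,5R,6R)-5-[3,4-bis(prop-2-enyloxy)phenyl]-6-formyl-7,8-dioxobicyclo[2.2.2]oct-2-en-2-yl}prop-2-enoyl]oxy}propanoate, via aldehyde ketal 17 (not isolated)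
Conditions: TFA/H2O/CH2Cl2, 0 → 25 °C
Reagents that add atoms: water O
Why: aqueous acid hydrolyses the dimethyl acetal quickly and the alpha-keto ketal more slowly to the 1,2-dione, conditions to which allyl ethers, both esters and the dienoate are stable and under which the C6 formyl stays trans to the aryl.

Step 10
Reactants: 18 the dione aldehyde of step 9
Product: 20 (1R,2R,3S,4R)-3-[3,4-bis(prop-2-enyloxy)phenyl]-6-[(1E)-3-({(2R)-3-[3,4-bis(prop-2-enyloxy)phenyl]-1-oxo-1-(prop-2-enyloxy)propan-2-yl}oxy)-3-oxoprop-1-enyl]cyclohex-5-ene-1,2,4-tricarboxylic acid, via dione acid 19 (not isolated)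
Conditions: NaClO2, NaH2PO4, 2-methylbut-2-ene, t-BuOH/THF/H2O, 0 → 25 °C; then H5IO6, 25 °C
Reagents that add atoms: sodium chlorite [Na+].[O-]Cl=O; periodic acid OI(O)(O)(O)(O)=O; water O
Why: Pinnick oxidation turns the C6 aldehyde into the acid without touching alkenes, and periodic acid then cleaves the 1,2-dione (Malaprade-type cleavage), opening the bicycle to the cyclohexene with cis carboxyls on the two former bridgeheads and leaving all stereocentres untouched.

Step 11
Reactants: 20 the tri-acid of step 10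
Product: 21 target, (1R,2R,3S,4R)-6-[(1E)-3-{[(1R)-1-carboxy-2-(3,4-dihydroxyphenyl)ethyl]oxy}-3-oxoprop-1-enyl]-3-(3,4-dihydroxyphenyl)cyclohex-5-ene-1,2,4-tricarboxylic acid
Conditions: Pd(PPh3)4 (10 mol%), morpholine (excess), degassed THF, 25 °C; dilute HCl work-up
Reagents that add atoms: none
Why: Tsuji–Trost deallylation with zerovalent palladium transfers the four allyl ethers and the allyl ester to morpholine under neutral conditions that should leave the dienoate ester, the ring alkene and all stereocentres intact.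

**Compound list**

1 | 4-bromobenzene-1,2-diol | Oc1ccc(Br)cc1O | starting material
2 | 4-bromo-1,2-bis(prop-2-enyloxy)benzene | C=CCOc1ccc(Br)cc1OCC=C | intermediate
3 | [3,4-bis(prop-2-enyloxy)phenyl]lithium | [Li]c1ccc(OCC=C)c(OCC=C)c1 | intermediate (not isolated)
4 | lithium [3,4-bis(prop-2-enyloxy)phenyl]tri(propan-2-yloxy)borate | [Li+].CC(C)O[B-](OC(C)C)(OC(C)C)c1ccc(OCC=C)c(OCC=C)c1 | intermediate (not isolated)
5 | [3,4-bis(prop-2-enyloxy)phenyl]boronic acid | OB(O)c1ccc(OCC=C)c(OCC=C)c1 | intermediate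
6 | (R)-danshensu, (2R)-3-(3,4-dihydroxyphenyl)-2-hydroxypropanoic acid | O[C@H](Cc1ccc(O)c(O)c1)C(=O)O | starting material
7 | prop-2-enyl (2R)-3-[3,4-bis(prop-2-enyloxy)phenyl]-2-hydroxypropanoate | O[C@H](Cc1ccc(OCC=C)c(OCC=C)c1)C(=O)OCC=C | intermediate
8 | 2-(diethoxyphosphoryl)acetic acid | CCOP(=O)(OCC)CC(=O)O | starting material
9 | prop-2-enyl (2R)-3-[3,4-bis(prop-2-enyloxy)phenyl]-2-{[2-(diethoxyphosphoryl)acetyl]oxy}propanoate | CCOP(=O)(OCC)CC(=O)O[C@H](Cc1ccc(OCC=C)c(OCC=C)c1)C(=O)OCC=C | intermediate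
10 | isovanillin, 3-hydroxy-4-methoxybenzaldehyde | COc1ccc(C=O)cc1O | starting material
11 | propynal | C#CC=O | starting material
12 | 4,4-dimethoxy-3-oxocyclohexa-1,5-diene-1-carbaldehyde (masked ortho-benzoquinone) | COC1(OC)C=CC(C=O)=CC1=O | intermediate (not isolated)
13 | 8,8-dimethoxy-7-oxobicyclo[2.2.2]octa-2,5-diene-2,6-dicarbaldehyde (achiral, mirror plane through C1, C4, C7, C8) | COC1(OC)C(=O)C2C(C=O)=CC1C=C2C=O | intermediate
14 | (1R,4R,5R,6R)-5-[3,4-bis(prop-2-enyloxy)phenyl]-8,8-dimethoxy-7-oxobicyclo[2.2.2]oct-2-ene-2,6-dicarbaldehyde | O=CC1=C[C@@H]2[C@H](c3ccc(OCC=C)c(OCC=C)c3)[C@@H](C=O)[C@H]1C(=O)C2(OC)OC | intermediate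
15 | (1R,4R,5R,6R)-5-[3,4-bis(prop-2-enyloxy)phenyl]-6-(dimethoxymethyl)-8,8-dimethoxy-7-oxobicyclo[2.2.2]oct-2-ene-2-carbaldehyde | O=CC1=C[C@@H]2[C@H](c3ccc(OCC=C)c(OCC=C)c3)[C@@H](C(OC)OC)[C@H]1C(=O)C2(OC)OC | intermediate
16 | prop-2-enyl (2R)-3-[3,4-bis(prop-2-enyloxy)phenyl]-2-{[(2E)-3-{(1R,4R,5R,6R)-5-[3,4-bis(prop-2-enyloxy)phenyl]-6-(dimethoxymethyl)-8,8-dimethoxy-7-oxobicyclo[2.2.2]oct-2-en-2-yl}prop-2-enoyl]oxy}propanoate | O=C(/C=C/C1=C[C@@H]2[C@H](c3ccc(OCC=C)c(OCC=C)c3)[C@@H](C(OC)OC)[C@H]1C(=O)C2(OC)OC)O[C@H](Cc1ccc(OCC=C)c(OCC=C)c1)C(=O)OCC=C | intermediate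
17 | the 6-formyl analogue of 16 with the 8,8-dimethoxy ketal still in place, (1R,4R,5R,6R) | O=C(/C=C/C1=C[C@@H]2[C@H](c3ccc(OCC=C)c(OCC=C)c3)[C@@H](C=O)[C@H]1C(=O)C2(OC)OC)O[C@H](Cc1ccc(OCC=C)c(OCC=C)c1)C(=O)OCC=C | intermediate (not isolated)
18 | prop-2-enyl (2R)-3-[3,4-bis(prop-2-enyloxy)phenyl]-2-{[(2E)-3-{(1R,4R,5R,6R)-5-[3,4-bis(prop-2-enyloxy)phenyl]-6-formyl-7,8-dioxobicyclo[2.2.2]oct-2-en-2-yl}prop-2-enoyl]oxy}propanoate | O=C(/C=C/C1=C[C@@H]2[C@H](c3ccc(OCC=C)c(OCC=C)c3)[C@@H](C=O)[C@H]1C(=O)C2=O)O[C@H](Cc1ccc(OCC=C)c(OCC=C)c1)C(=O)OCC=C | intermediate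
19 | (1R,2R,3S,4R)-3-[3,4-bis(prop-2-enyloxy)phenyl]-6-[(1E)-3-({(2R)-3-[3,4-bis(prop-2-enyloxy)phenyl]-1-oxo-1-(prop-2-enyloxy)propan-2-yl}oxy)-3-oxoprop-1-enyl]-7,8-dioxobicyclo[2.2.2]oct-5-ene-2-carboxylic acid | O=C(/C=C/C1=C[C@@H]2[C@H](c3ccc(OCC=C)c(OCC=C)c3)[C@@H](C(=O)O)[C@H]1C(=O)C2=O)O[C@H](Cc1ccc(OCC=C)c(OCC=C)c1)C(=O)OCC=C | intermediate (not isolated)
20 | (1R,2R,3S,4R)-3-[3,4-bis(prop-2-enyloxy)phenyl]-6-[(1E)-3-({(2R)-3-[3,4-bis(prop-2-enyloxy)phenyl]-1-oxo-1-(prop-2-enyloxy)propan-2-yl}oxy)-3-oxoprop-1-enyl]cyclohex-5-ene-1,2,4-tricarboxylic acid | O=C(/C=C/C1=C[C@@H](C(=O)O)[C@H](c2ccc(OCC=C)c(OCC=C)c2)[C@@H](C(=O)O)[C@H]1C(=O)O)O[C@H](Cc1ccc(OCC=C)c(OCC=C)c1)C(=O)OCC=C | intermediate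
21 | (1R,2R,3S,4R)-6-[(1E)-3-{[(1R)-1-carboxy-2-(3,4-dihydroxyphenyl)ethyl]oxy}-3-oxoprop-1-enyl]-3-(3,4-dihydroxyphenyl)cyclohex-5-ene-1,2,4-tricarboxylic acid | O=C(/C=C/C1=C[C@@H](C(=O)O)[C@H](c2ccc(O)c(O)c2)[C@@H](C(=O)O)[C@H]1C(=O)O)O[C@H](Cc1ccc(O)c(O)c1)C(=O)O | target

**Count and risks**

Total steps: 11. Longest linear sequence: 8 (steps 1, 2, 6, 7, 8, 9, 10, 11).

Step 6. The substrate is itself a chelating diene and may displace the chiral diene from rhodium, which would erode enantioselection; 1,2-arylation of a formyl group is a second failure path. Fallback: from 13 the arylation would be run without chiral control ([Rh(OH)(cod)]2, KOH, dioxane/H2O), which should give 14 together with its enantiomer, (1S,4S,5S,6S)-5-[3,4-bis(prop-2-enyloxy)phenyl]-8,8-dimethoxy-7-oxobicyclo[2.2.2]oct-2-ene-2,6-dicarbaldehyde F1. The mixture is carried through step 7, giving 15 and its enantiomer, the (1S,4S,5S,6S) mono-acetal F2. Step 8 with the enantiopure phosphonate 9 then gives 16 and its diastereomer with the (1S,4S,5S,6S) core and the (2R) side chain F3, which are separated by chromatography. The route is rejoined at 16.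

Step 5. The cycloaddition may take the opposite regiochemical sense, or dimerisation of 12 and addition of methanol to propynal may outrun it. Fallback: from 10, 12 is generated as before and trapped with acrolein, a dienophile class with established "ortho", endo behaviour towards such dienones. This should give racemic 8,8-dimethoxy-7-oxobicyclo[2.2.2]oct-5-ene-2,6-dicarbaldehyde (C2 formyl syn to the C5=C6 bridge) F4. IBX-mediated alpha,beta-dehydrogenation of its saturated aldehyde (DMSO, 70 °C) then introduces the C2=C3 double bond and returns to 13.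

Step 9. Hydrolysis of the alpha-keto ketal may stall, because the oxocarbenium ion next to the ketone is destabilised, and forcing acid may trigger skeletal rearrangement of the beta,gamma-unsaturated ketone. Fallback: from 16, NaBH4 (MeOH, 0 °C) reduces the C7 ketone to the 7-hydroxy-8,8-dimethoxy compound F5 (C7 configuration immaterial). Its now ordinary ketal and acetal hydrolyse under mild acid (dilute HCl, THF) to the 7-hydroxy-8-oxo 6-formyl compound F6. Periodic acid cleaves the acyloin to the cyclohexene 4-carboxylic acid with formyl groups on C1 and C2, (1R,2R,3R,4R)-configured core, F7. Pinnick oxidation of both aldehydes gives 20, where the route is rejoined.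

**Further compounds**

F1 | step 6 | (1S,4S,5S,6S)-5-[3,4-bis(prop-2-enyloxy)phenyl]-8,8-dimethoxy-7-oxobicyclo[2.2.2]oct-2-ene-2,6-dicarbaldehyde (enantiomer of 14) | O=CC1=C[C@H]2[C@@H](c3ccc(OCC=C)c(OCC=C)c3)[C@H](C=O)[C@@H]1C(=O)C2(OC)OC
F2 | step 6 | (1S,4S,5S,6S)-5-[3,4-bis(prop-2-enyloxy)phenyl]-6-(dimethoxymethyl)-8,8-dimethoxy-7-oxobicyclo[2.2.2]oct-2-ene-2-carbaldehyde (enantiomer of 15) | O=CC1=C[C@H]2[C@@H](c3ccc(OCC=C)c(OCC=C)c3)[C@H](C(OC)OC)[C@@H]1C(=O)C2(OC)OC
F3 | step 6 | diastereomer of 16 with (1S,4S,5S,6S) bicyclic core and (2R) side chain | O=C(/C=C/C1=C[C@H]2[C@@H](c3ccc(OCC=C)c(OCC=C)c3)[C@H](C(OC)OC)[C@@H]1C(=O)C2(OC)OC)O[C@H](Cc1ccc(OCC=C)c(OCC=C)c1)C(=O)OCC=C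
F4 | step 5 | racemic 8,8-dimethoxy-7-oxobicyclo[2.2.2]oct-5-ene-2,6-dicarbaldehyde, C2 formyl syn to the C5=C6 bridge (one enantiomer drawn) | O=C[C@H]1C[C@H]2C=C(C=O)[C@@H]1C(=O)C2(OC)OC
F5 | step 9 | 7-hydroxy analogue of 16 (C7 alcohol, configuration at C7 unspecified) | O=C(/C=C/C1=C[C@@H]2[C@H](c3ccc(OCC=C)c(OCC=C)c3)[C@@H](C(OC)OC)[C@H]1C(O)C2(OC)OC)O[C@H](Cc1ccc(OCC=C)c(OCC=C)c1)C(=O)OCC=C
F6 | step 9 | 6-formyl-7-hydroxy-8-oxo analogue of 18 (acyloin) | O=C(/C=C/C1=C[C@@H]2[C@H](c3ccc(OCC=C)c(OCC=C)c3)[C@@H](C=O)[C@H]1C(O)C2=O)O[C@H](Cc1ccc(OCC=C)c(OCC=C)c1)C(=O)OCC=C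
F7 | step 9 | (1R,2R,3R,4R)-configured cyclohex-5-ene core of 20 with C4 carboxylic acid and formyl groups on C1 and C2 | O=C(/C=C/C1=C[C@@H](C(=O)O)[C@H](c2ccc(OCC=C)c(OCC=C)c2)[C@@H](C=O)[C@H]1C=O)O[C@H](Cc1ccc(OCC=C)c(OCC=C)c1)C(=O)OCC=C
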